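(Readings and results are simulated for an exercise, noise included.)

Which set-up gives the most target, and does the way of charging matter?

| setting | violet | green | oak | larch | maple | birch |
|---|---|---|---|---|---|---|
| starting material | 0.25 M | 0.25 M | 0.25 M | 0.25 M (fed, over 2.40 min) | 0.25 M | 0.25 M |
| partner | 2 equiv | 4 equiv | 2.00 equiv | 2.00 equiv | 2.00 equiv | 2.00 equiv (fed, over 2.40 min) |
| protic impurity | 0.025 M | 0.025 M | 0.0250 M | 0.0250 M | 0.0250 M | 0.0250 M |
| initiator | 5 mol% | 5 mol% | 5 mol% | 5 mol% | 5 mol% | 5 mol% |
| radical scavenger | 1 mol% | 1 mol% | 1 mol% | 1 mol% | 1 mol% | 1 mol% |
| remark | run made earlier | run made earlier | a closed flask charged with all of it at once and left for 3.0 min | a stirred flask in which starting material is dosed at a steady rate over 2.40 min without added volume, worked up at 3.0 min | one stirred flow tank at steady state, fed with the mixture as stated, mean residence time 3.0 min | all but partner at the start; partner goes in evenly over 2.40 min, the run ends at 3.0 min |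
| time |  |  | 3.0 min | 3.0 min |  | 3.0 min |

violet run (percent of the starting material charged): time / min: target / % = 0.200: 0; 0.667: 87.3; 1.00: 89.0; 1.50: 88.2; 2.50: 90.8; 3.00: 86.7

green run (percent of the starting material charged): time / s: target / % = 10.0: 0.3; 12.0: 1.4; 20.0: 0.6; 40.0: 89.4

(scatter of a reading: 1 percentage point)

- the stated concentrations are those of everything mixed, before any reaction; amounts are the same in each set-up
- the analysis behind the earlier runs scatters by 1 percentage point, standard deviation
- the feed brings no volume worth counting
- the earlier runs were made in a closed, stirred flask
- a reading or a percentage of target counts all its forms, free or not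

* the set-up with the highest amount of target at the outlet or at the end, in percent of the starting material put in ("none" if the first two lie within 2 percentage points) (oak / larch / maple / birch / none)
* amount of target at the outlet or at the end, in percent of the starting material put in, oak
* amount of target at the outlet or at the end, in percent of the starting material put in, larch
* amount of target at the outlet or at the end, in percent of the starting material put in, maple
* amount of target at the outlet or at the end, in percent of the starting material put in, birch

I count turnovers. Starting material is the limiting reagent. If each protic impurity destroys one starting material, the target can reach one minus their ratio, 90.0%. I call this the impurity ceiling, the share of starting material left after that one-for-one loss. The later violet readings average 88.4%, which is less than the ceiling by 1.6 percentage points, against a scatter of 1 point per reading.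

Now I turn the settings. Time is not in the ceiling, so by hand more time gives nothing once the reaction is over. Violet reads 87.3% at 0.667 min and 86.7% at 3.00 min. Partner is not in the ceiling either. Green, with 4 equiv, reads 89.4% at 40.0 s, and violet, with 2 equiv, reads 87.3% at 40 s. Feeding leaves the ratio of whole charges as it was, so larch and birch keep the ceiling. Their last dose has 0.600 min to finish, and I expect that to do. The maple tank has the same ceiling, but its outlet carries some unreacted starting material. So I put oak, larch and birch near 88.4% and maple a little lower.

The forecast gives oak 88.8%, larch 88.5%, maple 85%, birch 88.5%, best none. It holds that “the order of addition shouldn't change that”.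

The flasks give oak 88.8%, larch 89.0%, maple 87.0% and birch 87.2%. Larch and oak differ by 0.20 points, inside the margin of 2 points, so the answer is none.

    initiator → 2 initiating radical (k = 0.00451 s⁻¹)
    starting material + initiating radical → capped initiator + first chain carrier (k = 4.42 × 10⁵ M⁻¹ s⁻¹)
    partner + first chain carrier → target + second chain carrier (k = 50500 M⁻¹ s⁻¹)
    starting material + second chain carrier → by-product + first chain carrier (k = 2.95 × 10⁵ M⁻¹ s⁻¹)
    first chain carrier → ended carrier (k = 5.62 s⁻¹)
    2 first chain carrier → ended chains A (k = 1.90 × 10⁷ M⁻¹ s⁻¹)
    2 second chain carrier → ended chains B (k = 3.30 × 10⁶ M⁻¹ s⁻¹)
    starting material + target ⇌ idle adduct, settled at all times (K = 17.2 M⁻¹)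
    starting material + protic impurity → quenched substrate (k = 48.2 M⁻¹ s⁻¹)
    first chain carrier + radical scavenger → ended chains C (k = 4.47 × 10⁷ M⁻¹ s⁻¹)

In oak, starting material meets protic impurity at the start, with a half-life by that step of 0.58 s at charged concentrations, against 2.6 min for the initiator. The first and second chain carriers then make target, idle adduct counted in. Maple ends 3 points from the ceiling. With protic impurity at 0.0125 M, the ceiling for larch rises by 5 points, and larch's target has moved by 5 points.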